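**Retrosynthetic overview**
1. Target ⇒ caged, diene-free keto-lactone. The two sorbyl units come last: C-acylation of the six-membered-ring ketone with sorbyl chloride, and a sorbyl ketone grown from a CH2OSi handle on the quaternary ring carbon (aldehyde, Nozaki–Hiyama–Kishi, oxidation). The tertiary ketol comes from Mn-catalysed hydration of an exo-methylene ketone.
2. The six-membered ring of the bicyclo[3.2.1]octane is closed by Michael addition of a methyl ketone to the β-carbon of a cyclopentenone.
3. Key disconnection: the central cyclopentane is cut at its two bonds between fully substituted carbons (acyl-bearing ring-fusion carbon to the methyl-bearing quaternary carbon; carbinol carbon to the lactone O–C(CH3) carbon). This is a formal [3+2] that closes the γ-lactone and the cyclopentane together.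
4. Enabling feature: the three ring carbons C(acyl)–CH–C(CH3)(O-acyl) sit between a ring ketone and the lactone oxygen. They can therefore be stored as a donor–acceptor cyclopropane (acyloxy donor, enone acceptor) inside a bicyclo[3.1.0]hex-3-en-2-one, and the lactone ester itself is the tether to a β-silyloxy enethioate.
5. That bicycle ⇐ type A photorearrangement of a symmetric p-quinol ester ⇐ 2,6-bis(hydroxymethyl)-4-methylphenol. Ring order: cyclopentenone (light), lactone plus cyclopentane (key step), cyclohexanone (Michael).

Key step: step 8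

Remark: the photorearrangement creates the first stereocentres from an achiral dienone, so 12–14 are racemic (one enantiomer drawn) and the enantiomers are separated in step 10; 5 and 10–12 are mixtures at the labile ester α-carbon.

**Step 1**
Reactants: 1 2,6-bis(hydroxymethyl)-4-methylphenol
Product: 2 2,6-bis{[(tert-butyldimethylsilyl)oxy]methyl}-4-methylphenol
Conditions: TBSCl (2.1 equiv), imidazole, DMF, 0 °C
Reagents that add atoms: tert-butyldimethylsilyl chloride, CC(C)(C)[Si](C)(C)Cl
Why: Imidazole-mediated silylation should take the two primary benzylic hydroxyls in preference to the hindered, hydrogen-bonded phenol (any aryl silyl ether is cleaved on work-up).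

**Step 2**
Reactants: 2 2,6-bis{[(tert-butyldimethylsilyl)oxy]methyl}-4-methylphenol
Product: 3 2,6-bis{[(tert-butyldimethylsilyl)oxy]methyl}-4-hydroxy-4-methylcyclohexa-2,5-dien-1-one (p-quinol)
Conditions: PhI(OAc)2, MeCN/H2O (3:1), 0 °C
Reagents that add atoms: water, O
Why: Oxidative dearomatization of a 4-alkylphenol with PhI(OAc)2: the phenoxenium-type intermediate is trapped by water at the methyl-bearing para carbon to give the achiral p-quinol.

**Step 3**
Reactants: 3 p-quinol; 4 2,2,5-trimethyl-1,3-dioxane-4,6-dione (methyl Meldrum's acid)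
Product: 5 quinol hydrogen methylmalonate, 3-({3,5-bis[(TBS-oxy)methyl]-1-methyl-4-oxocyclohexa-2,5-dien-1-yl}oxy)-2-methyl-3-oxopropanoic acid
Conditions: toluene, 90 °C
Reagents that add atoms: none
Why: Alcoholysis of the Meldrum's acid derivative (via its carboxyketene on heating) should acylate even the tertiary quinol hydroxyl without base, which avoids conjugate addition of the malonate C–H to the dienone.

**Step 4**
Reactants: 4 methyl Meldrum's acid; 6 ethanethiol
Product: 7 3-(ethylsulfanyl)-2-methyl-3-oxopropanoic acid
Conditions: EtSH (excess), sealed tube, 80 °C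
Reagents that add atoms: none
Why: Thiolysis of the Meldrum's acid derivative gives the malonic half-thioester, the usual two-carbon donor for decarboxylative Claisen chain extension.

**Step 5**
Reactants: 5 quinol hydrogen methylmalonate; 7 3-(ethylsulfanyl)-2-methyl-3-oxopropanoic acid
Product: 10 quinol β-keto thioester, S-ethyl 5-({3,5-bis[(TBS-oxy)methyl]-1-methyl-4-oxocyclohexa-2,5-dien-1-yl}oxy)-2,4-dimethyl-3,5-dioxopentanethioate, via acyl imidazolide 8 (not isolated), via magnesium half-thiomalonate 9 (not isolated)
Conditions: 5, CDI, THF, 23 °C; then 9 [from 7, Mg(OEt)2, THF], 23 °C; aq. HCl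
Reagents that add atoms: none
Why: Masamune–Brooks decarboxylative Claisen condensation: the magnesium enolate of the half-thioester is C-acylated by the acyl imidazolide and loses CO2, giving the β-keto thioester under near-neutral conditions that the dienone should tolerate.

**Step 6**
Reactants: 10 quinol β-keto thioester
Product: 11 S-ethyl 3-[(tert-butyldimethylsilyl)oxy]-2,4-dimethyl-5-oxo-5-(quinolyloxy)pent-2-enethioate (E/Z mixture)
Conditions: TBSOTf, Et3N, CH2Cl2, −78 °C
Reagents that add atoms: tert-butyldimethylsilyl trifluoromethanesulfonate, CC(C)(C)[Si](C)(C)OS(=O)(=O)C(F)(F)F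
Why: Soft enolization/O-silylation: the C–H between ketone and thioester is the most acidic, so the silyl enol ether should form in conjugation with the thioester; its E/Z geometry is lost at the radical stage of step 8.

**Step 7**
Reactants: 11 silyl enol ether quinol ester
Product: 12 rac-(1R*,5R*)-1,3-bis[(TBS-oxy)methyl]-6-methyl-2-oxobicyclo[3.1.0]hex-3-en-6-yl 3-(TBS-oxy)-5-(ethylsulfanyl)-2,4-dimethyl-5-oxopent-3-enoate (both epimers at C6)
Conditions: hν (365 nm), degassed benzene, 20 °C
Reagents that add atoms: none
Why: Type A (lumiketone) photorearrangement of a cross-conjugated cyclohexadienone: n,π* excitation, bonding between the two β-carbons and 1,4-shift of the quaternary carbon give the bicyclo[3.1.0]hex-3-en-2-one as a single constitution because the dienone is symmetric; the ring-fusion centres are set here (racemic), and both epimers at the acyloxy carbon are used.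

**Step 8**
Reactants: 12 rac-bicyclo[3.1.0]hexenone ester
Product: 13 rac-tricyclic keto-lactone thioester (cyclopentenone, central cyclopentane and γ-lactone, cis-syn-cis; lactone α-methyl cis to the silyloxy group)
Conditions: SmI2 (20 mol%), Sm powder (20 mol%), THF, 55 °C
Reagents that add atoms: none
Why: Proposed new method: SmI2 (divalent samarium) should reduce the cyclopropyl enone of 12 to a ketyl whose external cyclopropane bond opens to a trivalent-samarium dienolate and a tertiary α-acyloxy radical; this radical adds 5-exo-trig to the silyloxy-bearing β-carbon of the tethered enethioate (closing the γ-lactone), the resulting α-thioester radical adds 5-exo-trig to the α-carbon of the dienolate (closing the cyclopentane), and the new ketyl returns its electron to samarium, so the step is an isomerization. The closest known reaction type is the SmI2-catalysed radical-relay formal [3+2] cycloaddition of alkyl cyclopropyl ketones with alkenes (and its photocatalytic version with aryl cyclopropyl ketones), which has not been shown for an acyloxycyclopropyl enone, an ester tether or a tetrasubstituted acceptor. Both C6 epimers of 12 give the same planar radical, and the retained ring-fusion CH controls the rest: the cyclopentane must be cis-fused to ring A and the lactone cis-fused to the cyclopentane for geometric reasons, the lactone O–C(CH3) centre is set when the ester carbonyl is held over ring A by chelation to the samarium dienolate and the enethioate reaches the radical from the open side (lactone oxygen syn to the ring-A CH=), and the thioester-bearing carbon is set by chelation of the thioester carbonyl to the same samarium (thioester syn to the ring ketone). The step needs ring opening and both cyclizations to outrun reduction or β-elimination of the enolate, and 5-exo to beat 6-endo attack; catalytic SmI2 without a proton source, the acrylate-type polarization of the acceptor and the reversibility of ring opening should secure this. The lactone α-methyl centre is expected to form mainly with methyl cis to the silyloxy group (allylic strain in the cyclization) and is corrected in step 9.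

**Step 9**
Reactants: 13 rac-tricyclic keto-lactone thioester
Product: 14 rac-tricyclic keto-lactone thioester, epimer with the lactone α-methyl on the concave face
Conditions: LiN(i-Pr)2 (1.2 equiv), THF, −78 °C; then AcOH, −78 °C
Reagents that add atoms: none
Why: Kinetic protonation of the lactone lithium enolate (the most acidic C–H of 13) should occur from the convex face of the cis-fused bicyclic lactone, placing the methyl group on the concave face as in the target, whichever epimer entered.

**Step 10**
Reactants: 14 rac-tricyclic keto-lactone thioester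
Product: 15 tricyclic keto-lactone thioester, single enantiomer
Conditions: preparative SFC, amylose tris(3,5-dimethylphenylcarbamate) phase, CO2/i-PrOH
Reagents that add atoms: none
Why: Resolution of the racemate by chromatography on a chiral stationary phase; the enantiomer with the configuration of the target is carried on (assignment to be secured by anomalous-dispersion X-ray analysis of a later crystalline intermediate).

**Step 11**
Reactants: 15 tricyclic keto-lactone thioester
Product: 16 tricyclic keto-lactone methyl ketone
Conditions: MeZnI, PdCl2(PPh3)2 (5 mol%), toluene/THF, 23 °C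
Reagents that add atoms: methylzinc iodide, C[Zn]I
Why: Fukuyama coupling: palladium-catalysed reaction of the thioester with the organozinc should give the methyl ketone without touching the enone, the lactone or the silyl ethers.

**Step 12**
Reactants: 16 tricyclic keto-lactone methyl ketone
Product: 18 caged exo-methylene diketone lactone, via lithium enolate 17 (not isolated)
Conditions: LiN(SiMe3)2 (1.05 equiv), THF, −78 → 0 °C; aq. NH4Cl
Reagents that add atoms: none
Why: The methyl ketone gives the only kinetically accessible ketone enolate; intramolecular Michael addition to the cyclopentenone β-carbon (possible only on the face where the quaternary carbon holds the chain, which sets the new CH centre) closes the bicyclo[3.2.1]octane, and the resulting β-silyloxy enolate should lose silanolate (E1cB) on warming to give the exo-methylene ketone.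

**Step 13**
Reactants: 18 caged exo-methylene diketone lactone
Product: 20 caged tertiary α-ketol, via hydroperoxide 19 (not isolated)
Conditions: Mn(dpm)3 (10 mol%; dpm = 2,2,6,6-tetramethylheptane-3,5-dionate), PhSiH3, O2 (1 atm), i-PrOH/CH2Cl2, 0 °C; then PPh3
Reagents that add atoms: dioxygen, O=O
Why: Mukaiyama-type hydration of the enone (manganese-hydride hydrogen-atom transfer to the CH2 terminus, trapping of the tertiary α-keto radical by O2, reduction of the hydroperoxide): O2 should approach the two-carbon bridge from its exo face, syn to the one-carbon bridge, giving the tertiary alcohol with the methyl group endo.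

**Step 14**
Reactants: 20 caged tertiary α-ketol
Product: 21 caged primary alcohol
Conditions: HF·pyridine, pyridine, THF, 0 °C
Reagents that add atoms: none
Why: Fluoride-mediated desilylation should cleave the primary silyl ether much faster than the hindered tertiary one.

**Step 15**
Reactants: 21 caged primary alcohol
Product: 22 caged aldehyde
Conditions: Dess–Martin periodinane, NaHCO3, CH2Cl2, 23 °C
Reagents that add atoms: none
Why: Dess–Martin oxidation of the primary alcohol to the non-enolizable aldehyde; the tertiary alcohol and the ketones are inert.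

**Step 16**
Reactants: 23 (E)-but-2-enal
Product: 24 (1E,3E)-1-iodopenta-1,3-diene
Conditions: CHI3, CrCl2, THF, 0 °C
Reagents that add atoms: iodoform, IC(I)I
Why: Takai olefination of the aldehyde gives the (E)-alkenyl iodide.

**Step 17**
Reactants: 22 caged aldehyde; 24 (1E,3E)-1-iodopenta-1,3-diene
Product: 25 caged dienyl carbinol (both carbinol epimers)
Conditions: CrCl2 (4 equiv), NiCl2 (1 mol%), DMF, 23 °C
Reagents that add atoms: none
Why: Nozaki–Hiyama–Kishi coupling: the alkenylchromium reagent adds to the aldehyde in preference to ketones and lactone; the new carbinol centre is not controlled and is removed in step 18.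

**Step 18**
Reactants: 25 caged dienyl carbinol
Product: 26 caged (2E,4E)-dienone
Conditions: Dess–Martin periodinane, NaHCO3, CH2Cl2, 0 °C
Reagents that add atoms: none
Why: Dess–Martin oxidation of the dienylic alcohol gives the sorbyl ketone.

**Step 19**
Reactants: 26 caged (2E,4E)-dienone; 27 (2E,4E)-hexa-2,4-dienoyl chloride
Product: 28 O-silyl-protected target (tertiary TBS ether)
Conditions: MgBr2·OEt2, i-Pr2NEt, CH2Cl2, 23 °C
Reagents that add atoms: none
Why: Soft-enolization C-acylation: the six-membered-ring ketone has the only enolizable α-CH2, and its magnesium enolate is acylated on carbon to give the chelated, enolized 2-acyl ketone.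

**Step 20**
Reactants: 28 O-silyl-protected target
Product: 29 CNP0231466.1
Conditions: HF (48% aq.), MeCN, 0 → 23 °C
Reagents that add atoms: none
Why: Acidic fluoride cleavage of the tertiary silyl ether avoids base and thus retro-aldol cleavage of the β-hydroxy ketone.

**Compound list**
1 | 2,6-bis(hydroxymethyl)-4-methylphenol | Cc1cc(CO)c(O)c(CO)c1 | starting material
2 | 2,6-bis{[(tert-butyldimethylsilyl)oxy]methyl}-4-methylphenol | Cc1cc(CO[Si](C)(C)C(C)(C)C)c(O)c(CO[Si](C)(C)C(C)(C)C)c1 | intermediate
3 | 2,6-bis{[(tert-butyldimethylsilyl)oxy]methyl}-4-hydroxy-4-methylcyclohexa-2,5-dien-1-one | CC1(O)C=C(CO[Si](C)(C)C(C)(C)C)C(=O)C(CO[Si](C)(C)C(C)(C)C)=C1 | intermediate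
4 | 2,2,5-trimethyl-1,3-dioxane-4,6-dione | CC1C(=O)OC(C)(C)OC1=O | starting material
5 | quinol hydrogen methylmalonate | CC(C(=O)O)C(=O)OC1(C)C=C(CO[Si](C)(C)C(C)(C)C)C(=O)C(CO[Si](C)(C)C(C)(C)C)=C1 | intermediate
6 | ethanethiol | CCS | starting material
7 | 3-(ethylsulfanyl)-2-methyl-3-oxopropanoic acid | CCSC(=O)C(C)C(=O)O | intermediate
8 | acyl imidazolide of 5 | CC(C(=O)n1ccnc1)C(=O)OC1(C)C=C(CO[Si](C)(C)C(C)(C)C)C(=O)C(CO[Si](C)(C)C(C)(C)C)=C1 | intermediate
9 | magnesium bis[3-(ethylsulfanyl)-2-methyl-3-oxopropanoate] | CCSC(=O)C(C)C(=O)[O-].CCSC(=O)C(C)C(=O)[O-].[Mg+2] | intermediate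
10 | quinol β-keto thioester | CCSC(=O)C(C)C(=O)C(C)C(=O)OC1(C)C=C(CO[Si](C)(C)C(C)(C)C)C(=O)C(CO[Si](C)(C)C(C)(C)C)=C1 | intermediate
11 | quinol ester with β-silyloxy enethioate (E/Z mixture) | CCSC(=O)C(C)=C(O[Si](C)(C)C(C)(C)C)C(C)C(=O)OC1(C)C=C(CO[Si](C)(C)C(C)(C)C)C(=O)C(CO[Si](C)(C)C(C)(C)C)=C1 | intermediate
12 | rac-bicyclo[3.1.0]hex-3-en-2-one ester (both C6 epimers) | CC(C)(C)[Si](C)(C)OC[C@]12C(=O)C(CO[Si](C)(C)C(C)(C)C)=C[C@@H]2C1(C)OC(=O)C(C)C(O[Si](C)(C)C(C)(C)C)=C(C)C(=O)SCC | intermediate
13 | rac-tricyclic keto-lactone thioester, α-methyl cis to OTBS | CC(C)(C)[Si](C)(C)OC[C@]12C(=O)C(CO[Si](C)(C)C(C)(C)C)=C[C@@H]2[C@]3(C)OC(=O)[C@@H](C)[C@]3(O[Si](C)(C)C(C)(C)C)[C@]1(C)C(=O)SCC | intermediate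
14 | rac-tricyclic keto-lactone thioester, α-methyl on concave face | CC(C)(C)[Si](C)(C)OC[C@]12C(=O)C(CO[Si](C)(C)C(C)(C)C)=C[C@@H]2[C@]3(C)OC(=O)[C@H](C)[C@]3(O[Si](C)(C)C(C)(C)C)[C@]1(C)C(=O)SCC | intermediate
15 | tricyclic keto-lactone thioester, single enantiomer | CC(C)(C)[Si](C)(C)OC[C@]12C(=O)C(CO[Si](C)(C)C(C)(C)C)=C[C@@H]2[C@]3(C)OC(=O)[C@H](C)[C@]3(O[Si](C)(C)C(C)(C)C)[C@]1(C)C(=O)SCC | intermediate
16 | tricyclic keto-lactone methyl ketone | CC(C)(C)[Si](C)(C)OC[C@]12C(=O)C(CO[Si](C)(C)C(C)(C)C)=C[C@@H]2[C@]3(C)OC(=O)[C@H](C)[C@]3(O[Si](C)(C)C(C)(C)C)[C@]1(C)C(C)=O | intermediate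
17 | lithium enolate of the Michael adduct | CC(C)(C)[Si](C)(C)OC[C@]12C([O-])=C(CO[Si](C)(C)C(C)(C)C)[C@@H]3CC(=O)[C@@]1(C)[C@@]1(O[Si](C)(C)C(C)(C)C)[C@@H](C)C(=O)O[C@@]1(C)[C@@H]32.[Li+] | intermediate
18 | caged exo-methylene diketone lactone | CC(C)(C)[Si](C)(C)OC[C@]12C(=O)C(=C)[C@@H]3CC(=O)[C@@]1(C)[C@@]1(O[Si](C)(C)C(C)(C)C)[C@@H](C)C(=O)O[C@@]1(C)[C@@H]32 | intermediate
19 | caged tertiary hydroperoxide | CC(C)(C)[Si](C)(C)OC[C@]12C(=O)[C@@](C)(OO)[C@@H]3CC(=O)[C@@]1(C)[C@@]1(O[Si](C)(C)C(C)(C)C)[C@@H](C)C(=O)O[C@@]1(C)[C@@H]32 | intermediate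
20 | caged tertiary α-ketol | CC(C)(C)[Si](C)(C)OC[C@]12C(=O)[C@@](C)(O)[C@@H]3CC(=O)[C@@]1(C)[C@@]1(O[Si](C)(C)C(C)(C)C)[C@@H](C)C(=O)O[C@@]1(C)[C@@H]32 | intermediate
21 | caged primary alcohol | OC[C@]12C(=O)[C@@](C)(O)[C@@H]3CC(=O)[C@@]1(C)[C@@]1(O[Si](C)(C)C(C)(C)C)[C@@H](C)C(=O)O[C@@]1(C)[C@@H]32 | intermediate
22 | caged aldehyde | O=C[C@]12C(=O)[C@@](C)(O)[C@@H]3CC(=O)[C@@]1(C)[C@@]1(O[Si](C)(C)C(C)(C)C)[C@@H](C)C(=O)O[C@@]1(C)[C@@H]32 | intermediate
23 | (E)-but-2-enal | C/C=C/C=O | starting material
24 | (1E,3E)-1-iodopenta-1,3-diene | C/C=C/C=C/I | intermediate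
25 | caged dienyl carbinol (epimers at the carbinol) | C/C=C/C=C/C(O)[C@]12C(=O)[C@@](C)(O)[C@@H]3CC(=O)[C@@]1(C)[C@@]1(O[Si](C)(C)C(C)(C)C)[C@@H](C)C(=O)O[C@@]1(C)[C@@H]32 | intermediate
26 | caged (2E,4E)-dienone | C/C=C/C=C/C(=O)[C@]12C(=O)[C@@](C)(O)[C@@H]3CC(=O)[C@@]1(C)[C@@]1(O[Si](C)(C)C(C)(C)C)[C@@H](C)C(=O)O[C@@]1(C)[C@@H]32 | intermediate
27 | (2E,4E)-hexa-2,4-dienoyl chloride | C/C=C/C=C/C(=O)Cl | starting material
28 | O-silyl-protected target | C/C=C/C=C/C(=O)[C@]12C(=O)[C@@](C)(O)[C@@H]3\C(=C(O)/C=C/C=C/C)C(=O)[C@@]1(C)[C@@]1(O[Si](C)(C)C(C)(C)C)[C@@H](C)C(=O)O[C@@]1(C)[C@@H]32 | intermediate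
29 | CNP0231466.1 | C/C=C/C=C/C(=O)[C@]12C(=O)[C@@](C)(O)[C@@H]3\C(=C(O)/C=C/C=C/C)C(=O)[C@@]1(C)[C@@]1(O)[C@@H](C)C(=O)O[C@@]1(C)[C@@H]32 | target

**Totals**
Total steps: 20. Longest linear sequence: 18 steps (1–3, 5–15, 17–20).

**Steps most likely to fail**

Step 8 (Proposed new method). What may go wrong: the ring-opened samarium enolate may be reduced further or lose silanolate by β-elimination before the radical cyclizes; the second ring closure onto the hindered enolate carbon may be too slow; or the first cyclization may occur on the wrong face of the radical, giving the lactone anti to ring A. Fallback: the two bonds are made in two known operations. Starting from 12, stoichiometric SmI2 (2.5 equiv) with t-BuOH in THF at −78 °C should effect reductive cyclopropyl-ketone opening, 5-exo radical cyclization, second electron transfer and protonation to give the singly cyclized keto thioester lactone F1. Double deprotonation of F1 with LiN(i-Pr)2 and oxidation of the bis-enolate with Cu(2-ethylhexanoate)2 or Fe(acac)3 (intramolecular oxidative enolate coupling) should then close the cyclopentane and return to the route at 13.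

Step 7. What may go wrong: energy transfer to the silyloxy enethioate or its intramolecular [2+2] addition to the excited dienone may compete with the 1,4-shift, and the bicyclohexenone may react further under the lamp. Fallback: the chromophore is introduced after the light step. Starting from 10, irradiation at 365 nm should give the bicyclo[3.1.0]hexenone β-keto thioester F2, and silylation of F2 with TBSOTf/Et3N at −78 °C returns to the route at 12.

Step 9. What may go wrong: deprotonation at the γ-position of the enone instead of the hindered lactone α-C–H, addition of the lactone enolate to the ring ketone, or protonation from the concave face. Fallback: enolate formation and protonation are separated. Starting from 13, LiN(i-Pr)2 with Me3SiCl present at −100 °C (internal quench) should trap the enolate at once as the cyclic silyl ketene acetal F3; protonolysis of F3 with AcOH in wet THF from the convex face then returns to the route at 14.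

**Further compounds**
F1 | step 8 | singly cyclized keto thioester lactone (no bond yet between the two future quaternary carbons) | CC(C)(C)[Si](C)(C)OCC1C(=O)C(CO[Si](C)(C)C(C)(C)C)=C[C@@H]1[C@]1(C)OC(=O)C(C)[C@]1(O[Si](C)(C)C(C)(C)C)C(C)C(=O)SCC
F2 | step 7 | rac-bicyclo[3.1.0]hex-3-en-2-one β-keto thioester ester | CC(C)(C)[Si](C)(C)OC[C@]12C(=O)C(CO[Si](C)(C)C(C)(C)C)=C[C@@H]2C1(C)OC(=O)C(C)C(=O)C(C)C(=O)SCC
F3 | step 9 | rac-trimethylsilyl ketene acetal of the lactone of 13 | CC(C)(C)[Si](C)(C)OC[C@]12C(=O)C(CO[Si](C)(C)C(C)(C)C)=C[C@@H]2[C@]3(C)OC(O[Si](C)(C)C)=C(C)[C@]3(O[Si](C)(C)C(C)(C)C)[C@]1(C)C(=O)SCC
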